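## The problem

The target is made of two fully substituted six-membered rings that share nothing but one methylene carbon. Ring A is a phloroglucinol core: A1 carries the bridging CH2, A2 and A4 carry OH, A3 a prenyl group, A5 the (R)-2-methylbutanoyl group and A6 OMe. Ring B is a 4-hydroxypyran-2-one: O1, the lactone carbonyl C2, C3 with the bridging CH2, C4–OH, C5–Me and C6–Et. Three different carbon substituents must therefore be placed, each on its own ring carbon between two oxygen atoms, and ring B must be made without disturbing them. The only stereocentre is the α-carbon of the aryl ketone. Nothing in the molecule can control it or be controlled by it, so it has to be bought and then kept, although it sits next to a carbonyl group and is lost through the enol or enolate. The groups that do not tolerate rough treatment are: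

- the prenyl double bond between two phenols (acid closes a chroman; hydrogenation is excluded);
- the electron-rich free phloroglucinol (oxidation);
- the acidic enolic OH of ring B;
- any benzylic carbinol at A5 of a trialkoxybenzene, which ionises easily.

The feature that opens the key step is that O1–C2(=O)–C3 of ring B is an ester of the enol oxygen on C6, while C4–C5=C6 is what is left of a β-keto ester. Ring B is thus the cyclised O-acyl enol of methyl 2-methyl-3-oxopentanoate and a 3-arylpropanoic acid, and its C3–C4 bond can be made last.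

## Retrosynthesis

**Target 24 back to 21.** No skeletal bond is cut. The two phenols of 24 are traced to MOM ethers (23), the ketone of 23 to the carbinol 22, and 22 to its silyl ether 21. Carrying the ketone through the ring-B closure would offer the amide base a ketone α-proton more acidic than the ester α-proton it is meant to remove, and the (R)-centre would be lost. A carbinol has no such proton. The carbinol is masked with silicon and not with an acetal because it must be oxidised before the phenols are freed by acid: a free phloroglucinol carbinol would ionise. The forward direction asks for fluoride, a buffered oxidation and mild acid, in that order.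

**21 back to 20.** The C3–C4 bond of ring B is cut. Cutting O1–C2 instead would require a 2-(arylmethyl)-3,5-diketo ester, whose assembly means C-acylation at a carbon already carrying the bulky arylmethyl group. Cutting C3–CH2 would require a benzylic electrophile on a trialkoxybenzene, which is not a stable reagent. The C3–C4 cut opens ring B to the enol ester 20, in which only simple ester chemistry remains. The forward reaction is an intramolecular Claisen condensation; it needs the (Z) geometry of 20 and enolisation at the acyl CH2.

**20 back to 16 and 17.** The enol O–acyl bond (O1–C2) is cut, giving the 3-arylpropanoic acid 16 and the commercial β-keto ester 17. This is the most convergent cut available, with all of ring A on one side and all carbons of ring B but two on the other. The forward reaction must acylate the enolate 19 at oxygen, through the acid chloride 18, with the acyloxy group cis to the ester.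

**16 back to 12 and 13.** The bond from A1 to the side-chain CH2 is cut, and the three-carbon acid chain is traced to β-propiolactone 13. The neighbouring choice (formylation, two-carbon olefination, conjugate reduction that must spare the prenyl group, hydrolysis) costs four steps for the same bond. The precursor 12 has one ring hydrogen left, flanked by OMOM and OMe. The forward reaction is metalation to 14, exchange to 15 and copper-catalysed opening of 13 at its O-alkyl carbon.

**12 back to 5 and 8, and 8 back to 6.** The A5–C(acyl) bond is cut. The silyl ether 12 comes from carbinol 11, which comes from ketone 10; 10 is the product of aryllithium 9 (from 5) and the N-methoxy-N-methyl amide 8 of acid 6, made through imidazolide 7. Friedel–Crafts acylation would bring Lewis acid to the prenyl group and risk the stereocentre. The amide route releases the ketone only on work-up. The forward steps are metalation between OMOM and OMe, acylation, hydride reduction and silylation.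

**5 back to 2 and 3, and 2 back to 1.** The A3–CH2 bond of the prenyl group is cut. The symmetrical, commercial 5-methoxyresorcinol 1 gives the bis-MOM ether 2, whose carbon between the two OMOM groups is metalated first (4) and alkylated with prenyl bromide 3. After this step the two remaining ring positions are equivalent, so the first metalation is the only one in which the site is a question.

## Roads not taken

**Alternative 1:** The A4–O and A5–C(acyl) bonds of ring A would be made together. Fluoride (CsF) would turn the silyl triflate A2 into the A4–A5 aryne, and acid 6 would add across it. The methoxy group at A6 polarises the aryne, so the carboxylate oxygen attacks A4, the aryl anion at A5 attacks the acyl carbon, and the ortho-hydroxy ketone A1 results.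

- Merits: the enantiopure acid is used as such, the ketone appears at its final oxidation level under near-neutral conditions, and the reduction, silylation, desilylation and oxidation of the chosen plan are not needed. In this respect the road is better.
- Weak points: A2 is a pentasubstituted arene that needs several steps of its own. Plain O-arylation to the aryl ester competes with insertion. The prenyl alkene next to the aryne is a possible ene partner. No ring is formed, so ring B and its methylene link to A1 would still have to be made, in the presence of the epimerisable ketone.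
- Comparison: the chosen plan has to set against the step saving the reliability of the amide ketone synthesis, a single metalation logic for all three carbon substituents, and the absence of the ketone whenever strong base is used.

**Alternative 2:** The C4–C5 and O1–C2 bonds of ring B would be cut. The malonyl dichloride A4 would lose HCl to a chlorocarbonyl ketene, which acylates the silyl enol ether A5 of pentan-3-one at carbon; the enol oxygen then closes the lactone to give A3.

- Merits: ring B forms in one step with two bonds, from a symmetrical ketone, with no enol-ester geometry to control and no strong base. Here it is more convergent than the chosen plan and free of its geometric requirement.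
- Weak points: two equivalents of HCl and an acid chloride meet an enolisable chiral ketone and a very electron-rich ring. The phenols must be benzyl ethers, so the prenyl group cannot be present. It would have to be added after hydrogenolysis by C-alkylation of a free acylphloroglucinol that also carries the pyranone OH, a step with poor C/O selectivity. A4 itself needs an arylmethyl malonic acid and its conversion to the dichloride.
- Comparison: the chosen plan answers with all ring-A substituents, prenyl included, in place before ring closure, with base-only conditions that MOM ethers and the alkene tolerate, and with the stereocentre insulated during the closure.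

**Alternative 3:** Ring A would be assembled by cutting A2–A3 and A4–A5. Heating cyclobutenone A7 with siloxyalkyne A8 would open A7 to a vinylketene, add the alkyne, reopen and electrocyclise to the phenol A6.

- Merits: the positions of all six substituents are fixed by the mechanism and not by successive metalations of an ever more crowded ring, and the two phenols emerge differentiated. In regiochemical certainty this road is better.
- Weak points: A7 (with the stereocentre side chain and the propanoate chain) and A8 (a skipped enyne with a labile siloxyalkyne) are each multi-step targets. The thermal cascade has to run with a fully substituted vinylketene in the presence of the prenyl alkene. A6 is only a ring-A building block, so ring B would still be made as in the chosen plan.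
- Comparison: the chosen plan sets against it a commercial, symmetrical starting arene in which only the first metalation poses a regiochemical question, and a far shorter path to the same propanoic acid stage.

Key step: step 9

Assumption: the carbinol carbon created in step 5 is carried as a mixture of both configurations (compounds 11, 12, 14–16, 18, 20–22); this is of no consequence because step 11 returns it to a carbonyl carbon.

## Route

Step 1
Reactants: 1 5-methoxyresorcinol (5-methoxybenzene-1,3-diol)
Product: 2 1-methoxy-3,5-bis(methoxymethoxy)benzene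
Conditions: MOMCl, i-Pr2NEt, CH2Cl2, 0 °C → rt
Reagents that add atoms: chloromethyl methyl ether, COCCl
Why: Base-mediated O-alkylation of both phenols gives the bis-acetal; the MOM ethers direct all three later ortho-metalations and leave together in the last step.

Step 2
Reactants: 2 1-methoxy-3,5-bis(methoxymethoxy)benzene; 3 prenyl bromide (1-bromo-3-methylbut-2-ene)
Product: 5 5-methoxy-1,3-bis(methoxymethoxy)-2-(3-methylbut-2-enyl)benzene, via aryllithium 4 (not isolated)
Conditions: n-BuLi, TMEDA, THF, 0 °C; then CuI (10 mol %), prenyl bromide, −78 °C → rt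
Reagents that add atoms: none
Why: Directed ortho-metalation should favour the carbon flanked by two cooperating OMOM groups over those flanked by OMOM and the weaker OMe director; copper-assisted SN2 allylation of the aryl anion then gives the linear prenyl arene.

Step 3
Reactants: 6 (R)-2-methylbutanoic acid
Product: 8 (R)-N-methoxy-N,2-dimethylbutanamide, via acyl imidazolide 7 (not isolated)
Conditions: 1,1'-carbonyldiimidazole, CH2Cl2, 0 °C → rt; then MeNHOMe·HCl, rt
Reagents that add atoms: N,O-dimethylhydroxylamine hydrochloride, CNOC.Cl
Why: Amide coupling through the acyl imidazolide; no base able to enolise the acyl group is present, so the α-stereocentre is kept.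

Step 4
Reactants: 5 5-methoxy-1,3-bis(methoxymethoxy)-2-(3-methylbut-2-enyl)benzene; 8 (R)-N-methoxy-N,2-dimethylbutanamide
Product: 10 (2R)-1-[6-methoxy-2,4-bis(methoxymethoxy)-3-(3-methylbut-2-enyl)phenyl]-2-methylbutan-1-one, via aryllithium 9 (not isolated)
Conditions: n-BuLi, TMEDA, THF, 0 °C; then 8, −78 → 0 °C; aq. NH4Cl
Reagents that add atoms: none
Why: Ortho-metalation at one of the two equivalent ring CH positions between OMOM and OMe should outrun attack at the allylic-benzylic CH2. In the ketone synthesis from the N-methoxy-N-methyl amide the chelated tetrahedral adduct survives until the quench, so neither over-addition nor enolisation of the ketone can occur in the basic medium, and enolisation of 8 would cost conversion but not configuration.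

Step 5
Reactants: 10 (2R)-1-[6-methoxy-2,4-bis(methoxymethoxy)-3-(3-methylbut-2-enyl)phenyl]-2-methylbutan-1-one
Product: 11 (2R)-1-[6-methoxy-2,4-bis(methoxymethoxy)-3-(3-methylbut-2-enyl)phenyl]-2-methylbutan-1-ol (both configurations at C1)
Conditions: LiAlH4, THF, 0 °C; aq. potassium sodium tartrate
Reagents that add atoms: none
Why: Hydride reduction of the hindered aryl ketone; the new carbinol centre is formed without control and needs none, and with the carbonyl gone the neighbouring (R)-CH is no longer acidic. The non-acidic work-up avoids ionisation of the electron-rich benzylic alcohol.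

Step 6
Reactants: 11 (2R)-1-[6-methoxy-2,4-bis(methoxymethoxy)-3-(3-methylbut-2-enyl)phenyl]-2-methylbutan-1-ol
Product: 12 tert-butyl{(2R)-1-[6-methoxy-2,4-bis(methoxymethoxy)-3-(3-methylbut-2-enyl)phenyl]-2-methylbutoxy}dimethylsilane (both configurations at C1)
Conditions: TBSOTf, 2,6-lutidine, CH2Cl2, −78 °C
Reagents that add atoms: tert-butyldimethylsilyl trifluoromethanesulfonate, CC(C)(C)[Si](C)(C)OS(=O)(=O)C(F)(F)F
Why: Silyl triflate silylation of a hindered secondary alcohol; low temperature and excess lutidine should spare the aryl MOM ethers and the ionisable benzylic C–O bond. The silyl ether is inert to the organolithium, enolate and amide bases that follow and leaves with fluoride.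

Step 7
Reactants: 12 tert-butyl{(2R)-1-[6-methoxy-2,4-bis(methoxymethoxy)-3-(3-methylbut-2-enyl)phenyl]-2-methylbutoxy}dimethylsilane; 13 β-propiolactone (oxetan-2-one)
Product: 16 3-{3-[(2R)-1-(tert-butyldimethylsilyloxy)-2-methylbutyl]-2-methoxy-4,6-bis(methoxymethoxy)-5-(3-methylbut-2-enyl)phenyl}propanoic acid, via aryllithium 14 (not isolated), via arylmagnesium bromide 15 (not isolated)
Conditions: n-BuLi, TMEDA, THF, 0 °C; MgBr2·OEt2, −20 °C; CuBr·SMe2 (10 mol %), β-propiolactone, −30 → 0 °C; aq. NaH2PO4
Reagents that add atoms: none
Why: Ortho-metalation at the last ring CH (between OMOM and OMe), exchange to the Grignard reagent and copper-catalysed SN2 opening of the β-lactone at its O-alkyl carbon should deliver the 3-arylpropanoic acid in one operation. The weakly acidic work-up protects the MOM and benzylic silyl ethers.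

Step 8
Reactants: 16 3-{3-[(2R)-1-(tert-butyldimethylsilyloxy)-2-methylbutyl]-2-methoxy-4,6-bis(methoxymethoxy)-5-(3-methylbut-2-enyl)phenyl}propanoic acid; 17 methyl 2-methyl-3-oxopentanoate
Product: 20 methyl (Z)-3-[(3-{3-[(2R)-1-(tert-butyldimethylsilyloxy)-2-methylbutyl]-2-methoxy-4,6-bis(methoxymethoxy)-5-(3-methylbut-2-enyl)phenyl}propanoyl)oxy]-2-methylpent-2-enoate, via acid chloride 18 (not isolated), via sodium enolate 19 (not isolated)
Conditions: 16, 1-chloro-N,N,2-trimethylprop-1-en-1-amine, CH2Cl2, 0 °C → rt; 17, NaH, Et2O, 0 °C; then 18, −20 → 0 °C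
Reagents that add atoms: none
Why: The α-chloroenamine makes the acid chloride without HCl, so the acid-labile groups survive. O-acylation of the sodium enolate, held in ether as a chelate between the enolate oxygen and the ester carbonyl, should give the (Z)-enol ester, and the α-methyl group (C-acylation would build a quaternary carbon) together with the hard acyl chloride directs the attack to oxygen.

Step 9
Reactants: 20 methyl (Z)-3-[(3-{3-[(2R)-1-(tert-butyldimethylsilyloxy)-2-methylbutyl]-2-methoxy-4,6-bis(methoxymethoxy)-5-(3-methylbut-2-enyl)phenyl}propanoyl)oxy]-2-methylpent-2-enoate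
Product: 21 3-({3-[(2R)-1-(tert-butyldimethylsilyloxy)-2-methylbutyl]-2-methoxy-4,6-bis(methoxymethoxy)-5-(3-methylbut-2-enyl)phenyl}methyl)-6-ethyl-4-hydroxy-5-methylpyran-2-one
Conditions: 20 added to LiN(SiMe3)2 (3 equiv), THF, −78 → −20 °C; aq. NaH2PO4
Reagents that add atoms: none
Why: The amide base removes a proton from the CH2 next to the enol-ester carbonyl, and the ester enolate attacks the methyl ester held cis to it on the tetrasubstituted alkene; loss of methoxide forms C3–C4 and closes the pyranone, an intramolecular Claisen (Dieckmann) condensation. The closest known reaction type is the Dieckmann cyclisation of O-acylated hydroxy esters, which gives tetronic acids from α-acyloxy esters and 4-hydroxycoumarins from O-acyl salicylates, the latter being the same (Z)-β-acyloxy acrylate unit locked in a benzene ring. The one ring is closed in the 6-(enolendo)-exo-trig mode, which is allowed for an enolate. No stereocentre is formed; the (R)-centre has no acidifying neighbour at this stage because the ketone is masked as the silyl ether, and the carbinol centre is a spectator. The step needs deprotonation at the acyl CH2 and not at the γ-CH2 of the enoate: the (Z) geometry puts the ethyl group anti to the ester carbonyl, where carbonyl-directed γ-deprotonation by a lithium amide is slow. The same geometry is the condition for closure, since only with acyloxy and ester cis can the enolate carbon reach the ester carbon. Excess base converts the product at once into the aromatic pyranonate, which makes the closure irreversible, and low temperature with inverse addition restrains the competing loss of the β-keto ester enolate from the acyl enolate. MOM ethers, prenyl group and silyl ether carry no proton of comparable acidity.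

Step 10
Reactants: 21 3-({3-[(2R)-1-(tert-butyldimethylsilyloxy)-2-methylbutyl]-2-methoxy-4,6-bis(methoxymethoxy)-5-(3-methylbut-2-enyl)phenyl}methyl)-6-ethyl-4-hydroxy-5-methylpyran-2-one
Product: 22 6-ethyl-4-hydroxy-3-({3-[(2R)-1-hydroxy-2-methylbutyl]-2-methoxy-4,6-bis(methoxymethoxy)-5-(3-methylbut-2-enyl)phenyl}methyl)-5-methylpyran-2-one
Conditions: Bu4NF (3 equiv), THF, 0 °C → rt; pH 7 phosphate buffer
Reagents that add atoms: none
Why: Fluoride cleaves the Si–O bond while the pyranone sits as its ammonium salt; the neutral work-up keeps the electron-rich benzylic carbinol from ionising, and the crude carbinol is oxidised without storage.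

Step 11
Reactants: 22 6-ethyl-4-hydroxy-3-({3-[(2R)-1-hydroxy-2-methylbutyl]-2-methoxy-4,6-bis(methoxymethoxy)-5-(3-methylbut-2-enyl)phenyl}methyl)-5-methylpyran-2-one
Product: 23 6-ethyl-4-hydroxy-3-({2-methoxy-4,6-bis(methoxymethoxy)-3-[(2R)-2-methylbutanoyl]-5-(3-methylbut-2-enyl)phenyl}methyl)-5-methylpyran-2-one
Conditions: Dess–Martin periodinane, NaHCO3, CH2Cl2, 0 °C → rt
Reagents that add atoms: none
Why: Periodinane oxidation of the secondary benzylic alcohol under buffered, non-enolising conditions should return the aryl ketone with the (R)-centre intact; both carbinol epimers converge, and 2-substituted 1,3-dicarbonyl enols, MOM ethers and the prenyl alkene normally tolerate the reagent.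

Step 12
Reactants: 23 6-ethyl-4-hydroxy-3-({2-methoxy-4,6-bis(methoxymethoxy)-3-[(2R)-2-methylbutanoyl]-5-(3-methylbut-2-enyl)phenyl}methyl)-5-methylpyran-2-one
Product: 24 6-ethyl-4-hydroxy-3-({2,4-dihydroxy-6-methoxy-5-[(2R)-2-methylbutanoyl]-3-(3-methylbut-2-enyl)phenyl}methyl)-5-methylpyran-2-one (target)
Conditions: HCl (1.25 M in MeOH), MeOH, 0 °C → rt
Reagents that add atoms: none
Why: Acid-catalysed acetal exchange with methanol removes both aryl MOM ethers; dilute anhydrous acid at or below room temperature should leave the prenyl group uncyclised and the hindered ketone unenolised.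

## Compound list

1 | 5-methoxyresorcinol (5-methoxybenzene-1,3-diol) | COc1cc(O)cc(O)c1 | starting material
2 | 1-methoxy-3,5-bis(methoxymethoxy)benzene | COCOc1cc(OC)cc(OCOC)c1 | intermediate
3 | prenyl bromide (1-bromo-3-methylbut-2-ene) | CC(C)=CCBr | starting material
4 | [4-methoxy-2,6-bis(methoxymethoxy)phenyl]lithium | [Li]c1c(OCOC)cc(OC)cc1OCOC | intermediate (not isolated)
5 | 5-methoxy-1,3-bis(methoxymethoxy)-2-(3-methylbut-2-enyl)benzene | COCOc1cc(OC)cc(OCOC)c1CC=C(C)C | intermediate
6 | (R)-2-methylbutanoic acid | CC[C@@H](C)C(=O)O | starting material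
7 | (2R)-1-(imidazol-1-yl)-2-methylbutan-1-one | CC[C@@H](C)C(=O)n1ccnc1 | intermediate (not isolated)
8 | (R)-N-methoxy-N,2-dimethylbutanamide | CC[C@@H](C)C(=O)N(C)OC | intermediate
9 | [6-methoxy-2,4-bis(methoxymethoxy)-3-(3-methylbut-2-enyl)phenyl]lithium | [Li]c1c(OC)cc(OCOC)c(CC=C(C)C)c1OCOC | intermediate (not isolated)
10 | (2R)-1-[6-methoxy-2,4-bis(methoxymethoxy)-3-(3-methylbut-2-enyl)phenyl]-2-methylbutan-1-one | CC[C@@H](C)C(=O)c1c(OC)cc(OCOC)c(CC=C(C)C)c1OCOC | intermediate
11 | (2R)-1-[6-methoxy-2,4-bis(methoxymethoxy)-3-(3-methylbut-2-enyl)phenyl]-2-methylbutan-1-ol (both configurations at C1) | CC[C@@H](C)C(O)c1c(OC)cc(OCOC)c(CC=C(C)C)c1OCOC | intermediate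
12 | tert-butyl{(2R)-1-[6-methoxy-2,4-bis(methoxymethoxy)-3-(3-methylbut-2-enyl)phenyl]-2-methylbutoxy}dimethylsilane (both configurations at C1) | CC[C@@H](C)C(O[Si](C)(C)C(C)(C)C)c1c(OC)cc(OCOC)c(CC=C(C)C)c1OCOC | intermediate
13 | β-propiolactone (oxetan-2-one) | O=C1CCO1 | starting material
14 | {3-[(2R)-1-(tert-butyldimethylsilyloxy)-2-methylbutyl]-2-methoxy-4,6-bis(methoxymethoxy)-5-(3-methylbut-2-enyl)phenyl}lithium | CC[C@@H](C)C(O[Si](C)(C)C(C)(C)C)c1c(OC)c([Li])c(OCOC)c(CC=C(C)C)c1OCOC | intermediate (not isolated)
15 | {3-[(2R)-1-(tert-butyldimethylsilyloxy)-2-methylbutyl]-2-methoxy-4,6-bis(methoxymethoxy)-5-(3-methylbut-2-enyl)phenyl}magnesium bromide | CC[C@@H](C)C(O[Si](C)(C)C(C)(C)C)c1c(OC)c([Mg]Br)c(OCOC)c(CC=C(C)C)c1OCOC | intermediate (not isolated)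
16 | 3-{3-[(2R)-1-(tert-butyldimethylsilyloxy)-2-methylbutyl]-2-methoxy-4,6-bis(methoxymethoxy)-5-(3-methylbut-2-enyl)phenyl}propanoic acid | CC[C@@H](C)C(O[Si](C)(C)C(C)(C)C)c1c(OC)c(CCC(=O)O)c(OCOC)c(CC=C(C)C)c1OCOC | intermediate
17 | methyl 2-methyl-3-oxopentanoate | CCC(=O)C(C)C(=O)OC | starting material
18 | 3-{3-[(2R)-1-(tert-butyldimethylsilyloxy)-2-methylbutyl]-2-methoxy-4,6-bis(methoxymethoxy)-5-(3-methylbut-2-enyl)phenyl}propanoyl chloride | CC[C@@H](C)C(O[Si](C)(C)C(C)(C)C)c1c(OC)c(CCC(=O)Cl)c(OCOC)c(CC=C(C)C)c1OCOC | intermediate (not isolated)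
19 | sodium (Z)-1-methoxy-2-methyl-1-oxopent-2-en-3-olate | CC/C([O-])=C(\C)C(=O)OC.[Na+] | intermediate (not isolated)
20 | methyl (Z)-3-[(3-{3-[(2R)-1-(tert-butyldimethylsilyloxy)-2-methylbutyl]-2-methoxy-4,6-bis(methoxymethoxy)-5-(3-methylbut-2-enyl)phenyl}propanoyl)oxy]-2-methylpent-2-enoate | CC/C(OC(=O)CCc1c(OCOC)c(CC=C(C)C)c(OCOC)c(C(O[Si](C)(C)C(C)(C)C)[C@H](C)CC)c1OC)=C(\C)C(=O)OC | intermediate
21 | 3-({3-[(2R)-1-(tert-butyldimethylsilyloxy)-2-methylbutyl]-2-methoxy-4,6-bis(methoxymethoxy)-5-(3-methylbut-2-enyl)phenyl}methyl)-6-ethyl-4-hydroxy-5-methylpyran-2-one | CCc1oc(=O)c(Cc2c(OCOC)c(CC=C(C)C)c(OCOC)c(C(O[Si](C)(C)C(C)(C)C)[C@H](C)CC)c2OC)c(O)c1C | intermediate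
22 | 6-ethyl-4-hydroxy-3-({3-[(2R)-1-hydroxy-2-methylbutyl]-2-methoxy-4,6-bis(methoxymethoxy)-5-(3-methylbut-2-enyl)phenyl}methyl)-5-methylpyran-2-one | CCc1oc(=O)c(Cc2c(OCOC)c(CC=C(C)C)c(OCOC)c(C(O)[C@H](C)CC)c2OC)c(O)c1C | intermediate
23 | 6-ethyl-4-hydroxy-3-({2-methoxy-4,6-bis(methoxymethoxy)-3-[(2R)-2-methylbutanoyl]-5-(3-methylbut-2-enyl)phenyl}methyl)-5-methylpyran-2-one | CCc1oc(=O)c(Cc2c(OCOC)c(CC=C(C)C)c(OCOC)c(C(=O)[C@H](C)CC)c2OC)c(O)c1C | intermediate
24 | 6-ethyl-4-hydroxy-3-({2,4-dihydroxy-6-methoxy-5-[(2R)-2-methylbutanoyl]-3-(3-methylbut-2-enyl)phenyl}methyl)-5-methylpyran-2-one | CCc1oc(=O)c(Cc2c(O)c(CC=C(C)C)c(O)c(C(=O)[C@H](C)CC)c2OC)c(O)c1C | target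

## Step count and least certain steps

Total: 12 steps. Longest linear sequence: 11 steps (steps 1, 2 and 4–12, from 1); step 3 is a one-step branch.

**Step 9 (key step).** The acyl enolate may expel the β-keto ester enolate and fall apart to a ketene faster than it closes the ring, or the base may deprotonate the γ-CH2 of the enoate; either way material is diverted without ring closure. The fallback makes the C3–CH2 bond instead of C3–C4. It sets out from 12 and returns at 21:
- 12 is metalated as in step 7 to 14, which is quenched with DMF to give 3-[(2R)-1-(tert-butyldimethylsilyloxy)-2-methylbutyl]-2-methoxy-4,6-bis(methoxymethoxy)-5-(3-methylbut-2-enyl)benzaldehyde F1.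
- Separately, methyl 3-oxopentanoate is acylated at its γ-carbon (NaH, then n-BuLi; N-methoxy-N-methylpropanamide) to methyl 4-methyl-3,5-dioxoheptanoate F2, which is lactonised (DBU, toluene, reflux) to 6-ethyl-4-hydroxy-5-methylpyran-2-one F3.
- F1 and F3 are combined with Hantzsch ester and catalytic L-proline. Knoevenagel condensation gives the 3-arylmethylidene pyran-2,4-dione F4, which is reduced in the same flask to 21.

**Step 8.** The acylation may proceed with poor control of the enol-ester geometry, because the sodium chelate may not hold under the reaction conditions, or partly at carbon. The fallback corrects the geometry after the acylation and not during it. It sets out from 16 and returns at 20. Acid chloride 18 is coupled with 17 under amine conditions (Et3N, catalytic 4-dimethylaminopyridine, CH2Cl2), which should give 20 together with methyl (E)-3-[(3-{3-[(2R)-1-(tert-butyldimethylsilyloxy)-2-methylbutyl]-2-methoxy-4,6-bis(methoxymethoxy)-5-(3-methylbut-2-enyl)phenyl}propanoyl)oxy]-2-methylpent-2-enoate F5. F5 is separated, equilibrated with 20 by triplet-sensitised E/Z photoisomerisation (benzophenone, 365 nm), and recycled after each separation.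

**Step 7.** The hindered aryl metal may attack the lactone carbonyl (acyl–oxygen cleavage), or may not pass into a copper species reactive enough for substitution at the O-alkyl carbon. The fallback builds the chain in three steps. It sets out from 12 and returns at 16:
- 14 is alkylated with allyl bromide (CuI catalysis) to tert-butyl{(2R)-1-[2-methoxy-4,6-bis(methoxymethoxy)-5-(3-methylbut-2-enyl)-3-(prop-2-enyl)phenyl]-2-methylbutoxy}dimethylsilane F6.
- Hydroboration–oxidation (9-BBN; NaOH, H2O2), which selects the monosubstituted alkene over the prenyl group, gives 3-{3-[(2R)-1-(tert-butyldimethylsilyloxy)-2-methylbutyl]-2-methoxy-4,6-bis(methoxymethoxy)-5-(3-methylbut-2-enyl)phenyl}propan-1-ol F7.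
- Oxidation (TEMPO, PhI(OAc)2, MeCN–pH 7 buffer) gives 16.

**Step 2.** The first metalation may be insufficiently site-selective, with competition from the two carbons between OMOM and OMe. The fallback fixes the site with a halogen. It sets out from 1 and returns at 5:
- 1 is iodinated (I2, NaHCO3, water, 0 °C) at the carbon between the two hydroxyl groups to 2-iodo-5-methoxybenzene-1,3-diol F8.
- Protection (MOMCl, i-Pr2NEt) gives 2-iodo-5-methoxy-1,3-bis(methoxymethoxy)benzene F9.
- Iodine–lithium exchange (t-BuLi, THF, −78 °C) gives 4 with no choice of site, and 4 is alkylated with 3 as in step 2.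

**Step 11.** The hypervalent iodine reagent may oxidise the enolic pyranone further, or the acidic pyranone OH of 22 may ionise the benzylic carbinol before it is oxidised. The fallback masks the pyranone oxygen first. It sets out from 21 and returns at 24:
- 21 is O-alkylated (MOMCl, i-Pr2NEt) to 3-({3-[(2R)-1-(tert-butyldimethylsilyloxy)-2-methylbutyl]-2-methoxy-4,6-bis(methoxymethoxy)-5-(3-methylbut-2-enyl)phenyl}methyl)-6-ethyl-4-(methoxymethoxy)-5-methylpyran-2-one F10.
- Bu4NF gives 6-ethyl-3-({3-[(2R)-1-hydroxy-2-methylbutyl]-2-methoxy-4,6-bis(methoxymethoxy)-5-(3-methylbut-2-enyl)phenyl}methyl)-4-(methoxymethoxy)-5-methylpyran-2-one F11.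
- Dess–Martin periodinane gives 6-ethyl-3-({2-methoxy-4,6-bis(methoxymethoxy)-3-[(2R)-2-methylbutanoyl]-5-(3-methylbut-2-enyl)phenyl}methyl)-4-(methoxymethoxy)-5-methylpyran-2-one F12.
- The acid of step 12 then removes all three MOM groups to give 24.

## Further compounds

F1 | step 9 | 3-[(2R)-1-(tert-butyldimethylsilyloxy)-2-methylbutyl]-2-methoxy-4,6-bis(methoxymethoxy)-5-(3-methylbut-2-enyl)benzaldehyde | CC[C@@H](C)C(O[Si](C)(C)C(C)(C)C)c1c(OC)c(C=O)c(OCOC)c(CC=C(C)C)c1OCOC
F2 | step 9 | methyl 4-methyl-3,5-dioxoheptanoate | CCC(=O)C(C)C(=O)CC(=O)OC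
F3 | step 9 | 6-ethyl-4-hydroxy-5-methylpyran-2-one | CCc1oc(=O)cc(O)c1C
F4 | step 9 | 3-({3-[(2R)-1-(tert-butyldimethylsilyloxy)-2-methylbutyl]-2-methoxy-4,6-bis(methoxymethoxy)-5-(3-methylbut-2-enyl)phenyl}methylidene)-6-ethyl-5-methylpyran-2,4-dione (alkene geometry not defined) | CCC1=C(C)C(=O)C(=Cc2c(OCOC)c(CC=C(C)C)c(OCOC)c(C(O[Si](C)(C)C(C)(C)C)[C@H](C)CC)c2OC)C(=O)O1
F5 | step 8 | methyl (E)-3-[(3-{3-[(2R)-1-(tert-butyldimethylsilyloxy)-2-methylbutyl]-2-methoxy-4,6-bis(methoxymethoxy)-5-(3-methylbut-2-enyl)phenyl}propanoyl)oxy]-2-methylpent-2-enoate | CC/C(OC(=O)CCc1c(OCOC)c(CC=C(C)C)c(OCOC)c(C(O[Si](C)(C)C(C)(C)C)[C@H](C)CC)c1OC)=C(/C)C(=O)OC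
F6 | step 7 | tert-butyl{(2R)-1-[2-methoxy-4,6-bis(methoxymethoxy)-5-(3-methylbut-2-enyl)-3-(prop-2-enyl)phenyl]-2-methylbutoxy}dimethylsilane | CC[C@@H](C)C(O[Si](C)(C)C(C)(C)C)c1c(OC)c(CC=C)c(OCOC)c(CC=C(C)C)c1OCOC
F7 | step 7 | 3-{3-[(2R)-1-(tert-butyldimethylsilyloxy)-2-methylbutyl]-2-methoxy-4,6-bis(methoxymethoxy)-5-(3-methylbut-2-enyl)phenyl}propan-1-ol | CC[C@@H](C)C(O[Si](C)(C)C(C)(C)C)c1c(OC)c(CCCO)c(OCOC)c(CC=C(C)C)c1OCOC
F8 | step 2 | 2-iodo-5-methoxybenzene-1,3-diol | COc1cc(O)c(I)c(O)c1
F9 | step 2 | 2-iodo-5-methoxy-1,3-bis(methoxymethoxy)benzene | COCOc1cc(OC)cc(OCOC)c1I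
F10 | step 11 | 3-({3-[(2R)-1-(tert-butyldimethylsilyloxy)-2-methylbutyl]-2-methoxy-4,6-bis(methoxymethoxy)-5-(3-methylbut-2-enyl)phenyl}methyl)-6-ethyl-4-(methoxymethoxy)-5-methylpyran-2-one | CCc1oc(=O)c(Cc2c(OCOC)c(CC=C(C)C)c(OCOC)c(C(O[Si](C)(C)C(C)(C)C)[C@H](C)CC)c2OC)c(OCOC)c1C
F11 | step 11 | 6-ethyl-3-({3-[(2R)-1-hydroxy-2-methylbutyl]-2-methoxy-4,6-bis(methoxymethoxy)-5-(3-methylbut-2-enyl)phenyl}methyl)-4-(methoxymethoxy)-5-methylpyran-2-one | CCc1oc(=O)c(Cc2c(OCOC)c(CC=C(C)C)c(OCOC)c(C(O)[C@H](C)CC)c2OC)c(OCOC)c1C
F12 | step 11 | 6-ethyl-3-({2-methoxy-4,6-bis(methoxymethoxy)-3-[(2R)-2-methylbutanoyl]-5-(3-methylbut-2-enyl)phenyl}methyl)-4-(methoxymethoxy)-5-methylpyran-2-one | CCc1oc(=O)c(Cc2c(OCOC)c(CC=C(C)C)c(OCOC)c(C(=O)[C@H](C)CC)c2OC)c(OCOC)c1C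
A1 | alternative 1 | (2R)-1-[2-hydroxy-6-methoxy-4-(methoxymethoxy)-3-(3-methylbut-2-enyl)phenyl]-2-methylbutan-1-one | COc1cc(OCOC)c(CC=C(C)C)c(O)c1C(=O)[C@H](C)CC
A2 | alternative 1 | 3-methoxy-5-(methoxymethoxy)-6-(3-methylbut-2-enyl)-2-(trimethylsilyl)phenyl trifluoromethanesulfonate | COc1cc(OCOC)c(CC=C(C)C)c(OS(=O)(=O)C(F)(F)F)c1[Si](C)(C)C
A3 | alternative 2 | 3-({4,6-bis(benzyloxy)-2-methoxy-3-[(2R)-2-methylbutanoyl]phenyl}methyl)-6-ethyl-4-hydroxy-5-methylpyran-2-one | CCc1oc(=O)c(Cc2c(OCc3ccccc3)cc(OCc3ccccc3)c(C(=O)[C@H](C)CC)c2OC)c(O)c1C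
A4 | alternative 2 | 2-({4,6-bis(benzyloxy)-2-methoxy-3-[(2R)-2-methylbutanoyl]phenyl}methyl)propanedioyl dichloride | CC[C@@H](C)C(=O)c1c(OC)c(CC(C(=O)Cl)C(=O)Cl)c(OCc2ccccc2)cc1OCc1ccccc1
A5 | alternative 2 | (Z)-trimethyl(pent-2-en-3-yloxy)silane | C/C=C(\O[Si](C)(C)C)CC
A6 | alternative 3 | methyl 3-{3-[(2R)-1-(tert-butyldimethylsilyloxy)-2-methylbutyl]-6-hydroxy-2-methoxy-5-(3-methylbut-2-enyl)-4-(triisopropylsilyloxy)phenyl}propanoate | COC(=O)CCc1c(O)c(CC=C(C)C)c(O[Si](C(C)C)(C(C)C)C(C)C)c(C(O[Si](C)(C)C(C)(C)C)[C@H](C)CC)c1OC
A7 | alternative 3 | methyl 3-{3-[(2R)-1-(tert-butyldimethylsilyloxy)-2-methylbutyl]-2-methoxy-4-oxocyclobut-2-en-1-yl}propanoate | COC(=O)CCC1C(=O)C(C(O[Si](C)(C)C(C)(C)C)[C@H](C)CC)=C1OC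
A8 | alternative 3 | triisopropyl[(5-methylhex-4-en-1-yn-1-yl)oxy]silane | CC(C)=CCC#CO[Si](C(C)C)(C(C)C)C(C)C
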